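**Strategy.** Each ε-ring is cut across C1–C6 and C2–C3 (carotenoid numbering) into a diene C3=C4–C5(Me)=C6 and a methacrylate C1=C2, joined through an ester between the C7 oxygen and the carbon that becomes one geminal methyl group. One intramolecular Diels–Alder reaction closes the ring; A(1,3) strain between the C5 methyl and C7 relays the (S)-carbinol at C7 to C6. The lactone, absent from the target, is then dismantled: its carbonyl is reduced to methyl and the C7 oxygen is transposed to C9 (Meyer–Schuster), giving (R)-α-ionone, which is carried through the C15 phosphonium salt to a double Wittig reaction with the C10 dialdehyde.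

Key step: step 5

Remark: carotenoid numbering is used throughout (C1 gem-dimethyl carbon, C2 and C3 the ring CH2 groups, C4=C5 the ring double bond, C5 bearing the methyl C18, C6 the stereocentre, C7 onward the chain). Compounds 8, 9 and 11 are drawn as the trans-fused isomers; their C1 epimers, if formed, converge at 12.

Assumption: (R,R)-ProPhenol is written as the ligand that gives (4S)-5; if the first run (Mosher ester analysis) shows the opposite sense, (S,S)-ProPhenol is used instead.

Step 1
Reactants: 1 (2E)-3-methylpent-2-en-4-yn-1-ol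
Product: 2 (2E)-3-methylpenta-2,4-dien-1-ol
Conditions: H2 (1 atm, 1 equiv), Pd/CaCO3 poisoned with Pb(OAc)2, quinoline, EtOAc, 0 °C
Reagents that add atoms: none
Why: Lindlar semihydrogenation reduces the terminal alkyne of the conjugated enyne to a vinyl group by syn addition of one equivalent of H2 and leaves the trisubstituted (E)-alkene, and with it the later cis relation of the C5 methyl to C7, untouched.

Step 2
Reactants: 2 (2E)-3-methylpenta-2,4-dien-1-ol
Product: 3 (2E)-3-methylpenta-2,4-dienal
Conditions: activated MnO2 (10 equiv), CH2Cl2, rt; filtered and used as a solution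
Reagents that add atoms: none
Why: MnO2 oxidises allylic alcohols selectively to enals under neutral conditions without E/Z isomerisation, and the volatile dienal is used directly in solution.

Step 3
Reactants: 3 (2E)-3-methylpenta-2,4-dienal, 4 propyne
Product: 5 (4S,5E)-6-methylocta-5,7-dien-2-yn-4-ol
Conditions: propyne (3 equiv), Me2Zn (3 equiv), (R,R)-ProPhenol (10 mol %), Ph3P=O (20 mol %), toluene, 0 °C; H2O
Reagents that add atoms: propyne, CC#C
Why: The dinuclear zinc ProPhenol-catalysed alkynylation (Trost) adds the propynylzinc formed in the flask to one enantiotopic face of enals, so the catalyst sets the (S) configuration at C7, the carbon whose only role is to relay chirality to C6.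

Step 4
Reactants: 5 (4S,5E)-6-methylocta-5,7-dien-2-yn-4-ol, 6 methacryloyl chloride
Product: 7 (4S,5E)-6-methylocta-5,7-dien-2-yn-4-yl 2-methylprop-2-enoate
Conditions: methacryloyl chloride (1.3 equiv), Et3N (2 equiv), DMAP (0.1 equiv), BHT (trace), CH2Cl2, 0 °C
Reagents that add atoms: methacryloyl chloride, C=C(C)C(=O)Cl
Why: DMAP-catalysed acylation of the secondary alcohol by the acid chloride under basic conditions gives the ester without ionising the doubly activated C7–O bond.

Step 5
Reactants: 7 (4S,5E)-6-methylocta-5,7-dien-2-yn-4-yl 2-methylprop-2-enoate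
Product: 8 (3S,3aS,7aS)-4,7a-dimethyl-3-(prop-1-yn-1-yl)-3a,6,7,7a-tetrahydro-2-benzofuran-1(3H)-one
Conditions: 1,2-dichlorobenzene (0.01 M), BHT (0.1 equiv), argon, 180 °C
Reagents that add atoms: none
Why: This is a thermal type 1 intramolecular Diels–Alder reaction of an ester-tethered 1,3,8-nonatriene, the closest known type being the cyclisation of pentadienyl acrylates: a concerted, asynchronous [4+2] cycloaddition in which the methacrylate C1=C2 adds across the diene C3=C4–C5=C6, forming C1–C6 and C2–C3 at once and leaving the C4=C5 double bond. The six-membered carbocycle closes in the [4+2] mode and the five-membered lactone ring (C6–C7–O–C(=O)–C1) is the fused consequence of the tether, which permits only the fused and not a bridged orientation and so overrides the opposed directing effects of the C5 methyl and the C6 substituent. C6 is set by C7: A(1,3) strain between the C5 methyl and C7 holds the C7–H bond in the diene plane syn to that methyl, so the ester oxygen lies on one diene face and the propynyl group on the other, and the dienophile can reach C6 only from the oxygen face, which for (S)-C7 gives the (R) configuration that C6 has in the target. The ring-fusion centre C1 depends on exo versus endo folding, but this is without consequence because C1 becomes the gem-dimethyl carbon in step 7. The step needs chemoselectivity (the isolated alkyne is not placed to react) and suppression of methacrylate polymerisation or acyloxy shift, which high dilution, BHT and the accessible s-cis diene (C6–H inside) should secure.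

Step 6
Reactants: 8 (3S,3aS,7aS)-4,7a-dimethyl-3-(prop-1-yn-1-yl)-3a,6,7,7a-tetrahydro-2-benzofuran-1(3H)-one
Product: 9 (3S,3aS,7aS)-4,7a-dimethyl-3-(prop-1-yn-1-yl)-1,3,3a,6,7,7a-hexahydro-2-benzofuran-1-ol (anomer mixture)
Conditions: i-Bu2AlH (1.2 equiv), CH2Cl2, −78 °C; aq. KNaC4H4O6
Reagents that add atoms: none
Why: DIBAL reduction of a γ-lactone at −78 °C stops at the lactol because the tetrahedral aluminate is stable, alkyne and alkene are untouched, and the new anomeric centre is inconsequential.

Step 7
Reactants: 9 lactol (as above), 10 4-methylbenzenesulfonohydrazide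
Product: 12 (1S)-1-[(1R)-2,6,6-trimethylcyclohex-2-en-1-yl]but-2-yn-1-ol, via hydroxy tosylhydrazone 11 (not isolated)
Conditions: TsNHNH2 (1.2 equiv), EtOH, 50 °C; evaporate; catecholborane (3 equiv), CHCl3, 0 °C to rt; NaOAc·3H2O, reflux
Reagents that add atoms: none
Why: The lactol opens to its hydroxy aldehyde, which condenses with the hydrazide, and the Kabalka variant of the Caglioti reduction (hydride addition to C=N, then loss of sulfinate and N2) turns CH=N into CH3 under nearly neutral conditions that spare the propargylic alcohol, so that C1 becomes the gem-dimethyl carbon and is no longer stereogenic.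

Step 8
Reactants: 12 (1S)-1-[(1R)-2,6,6-trimethylcyclohex-2-en-1-yl]but-2-yn-1-ol
Product: 13 (3E)-4-[(1R)-2,6,6-trimethylcyclohex-2-en-1-yl]but-3-en-2-one, (R)-α-ionone
Conditions: VO(OSiPh3)3 (5 mol %), toluene, 100 °C
Reagents that add atoms: none
Why: The oxovanadium-catalysed Meyer–Schuster rearrangement runs through a [3,3] shift of the propargyl vanadate to an allenolate that tautomerises to the (E)-enone, moving the C7 oxygen to C9 without π-activation of the alkyne (which in this 1,5-enyne would invite cycloisomerisation) and without touching C6.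

Step 9
Reactants: 13 (R)-α-ionone, 14 vinylmagnesium bromide
Product: 15 (1E)-3-methyl-1-[(1R)-2,6,6-trimethylcyclohex-2-en-1-yl]penta-1,4-dien-3-ol (both C3 epimers)
Conditions: CH2=CHMgBr (1.5 equiv), THF, −30 to 0 °C; H2O
Reagents that add atoms: vinylmagnesium bromide, C=C[Mg]Br
Why: Grignard 1,2-addition of the vinyl reagent to the enone carbonyl at low temperature gives the tertiary bis-allylic alcohol, whose new carbinol centre is lost in the next step.

Step 10
Reactants: 15 vinyl-α-ionol (as above), 16 triphenylphosphine hydrobromide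
Product: 17 [(2E,4E)-3-methyl-5-[(1R)-2,6,6-trimethylcyclohex-2-en-1-yl]penta-2,4-dien-1-yl]triphenylphosphonium bromide
Conditions: Ph3P·HBr (1.0 equiv), MeOH, 0 °C to rt; crystallisation from EtOAc
Reagents that add atoms: triphenylphosphine hydrobromide, [Br-].[PH+](c1ccccc1)(c1ccccc1)c1ccccc1
Why: Ph3P·HBr ionises the tertiary alcohol to a pentadienyl cation that PPh3 captures at the unhindered terminus C11 (allylic transposition), the established way from vinyl-ionols to C15 Wittig salts, and the (9E) salt should be purified by crystallisation.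

Step 11
Reactants: 17 C15 phosphonium bromide (2.2 equiv), 18 (2E,4E,6E)-2,7-dimethylocta-2,4,6-trienedial
Product: 21 (6R,6'R)-ε,ε-carotene, via ylide 19 (not isolated), via C25 aldehyde 20 (not isolated)
Conditions: NaOMe (2.3 equiv), MeOH/CH2Cl2, 0 °C to rt; then reflux in heptane under N2 in the dark; crystallisation
Reagents that add atoms: (2E,4E,6E)-2,7-dimethylocta-2,4,6-trienedial, O=C/C(C)=C/C=C/C=C(C)/C=O
Why: Twofold Wittig olefination of the symmetrical C10 dialdehyde with the semistabilised C15 ylide forms both C11=C12 bonds, and the 11Z isomers formed alongside should be converted to the all-E polyene by the usual thermal isomerisation of carotenoids, from which the product crystallises.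

**Compound list**

1 | (2E)-3-methylpent-2-en-4-yn-1-ol | C#C/C(C)=C/CO | starting material
2 | (2E)-3-methylpenta-2,4-dien-1-ol | C=C/C(C)=C/CO | intermediate
3 | (2E)-3-methylpenta-2,4-dienal | C=C/C(C)=C/C=O | intermediate
4 | propyne | CC#C | starting material
5 | (4S,5E)-6-methylocta-5,7-dien-2-yn-4-ol | CC#C[C@@H](O)/C=C(C)/C=C | intermediate
6 | methacryloyl chloride | C=C(C)C(=O)Cl | starting material
7 | (4S,5E)-6-methylocta-5,7-dien-2-yn-4-yl 2-methylprop-2-enoate | CC#C[C@@H](OC(=O)C(C)=C)/C=C(C)/C=C | intermediate
8 | (3S,3aS,7aS)-4,7a-dimethyl-3-(prop-1-yn-1-yl)-3a,6,7,7a-tetrahydro-2-benzofuran-1(3H)-one (trans-fused; C3 = C7, C3a = C6, C7a = C1 of the carotenoid numbering) | CC#C[C@H]1OC(=O)[C@@]2(C)CCC=C(C)[C@H]12 | intermediate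
9 | (3S,3aS,7aS)-4,7a-dimethyl-3-(prop-1-yn-1-yl)-1,3,3a,6,7,7a-hexahydro-2-benzofuran-1-ol (anomer mixture) | CC#C[C@H]1OC(O)[C@@]2(C)CCC=C(C)[C@H]12 | intermediate
10 | 4-methylbenzenesulfonohydrazide | Cc1ccc(cc1)S(=O)(=O)NN | starting material
11 | N'-[(E)-{(1S,2S)-2-[(1S)-1-hydroxybut-2-yn-1-yl]-1,3-dimethylcyclohex-3-en-1-yl}methylidene]-4-methylbenzenesulfonohydrazide | CC#C[C@@H](O)[C@H]1C(C)=CCC[C@]1(C)/C=N/NS(=O)(=O)c1ccc(C)cc1 | intermediate (not isolated)
12 | (1S)-1-[(1R)-2,6,6-trimethylcyclohex-2-en-1-yl]but-2-yn-1-ol | CC#C[C@@H](O)[C@H]1C(C)=CCCC1(C)C | intermediate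
13 | (3E)-4-[(1R)-2,6,6-trimethylcyclohex-2-en-1-yl]but-3-en-2-one, (R)-α-ionone | CC(=O)/C=C/[C@H]1C(C)=CCCC1(C)C | intermediate
14 | vinylmagnesium bromide | C=C[Mg]Br | starting material
15 | (1E)-3-methyl-1-[(1R)-2,6,6-trimethylcyclohex-2-en-1-yl]penta-1,4-dien-3-ol (C3 epimer mixture) | C=CC(C)(O)/C=C/[C@H]1C(C)=CCCC1(C)C | intermediate
16 | triphenylphosphine hydrobromide | [Br-].[PH+](c1ccccc1)(c1ccccc1)c1ccccc1 | starting material
17 | [(2E,4E)-3-methyl-5-[(1R)-2,6,6-trimethylcyclohex-2-en-1-yl]penta-2,4-dien-1-yl]triphenylphosphonium bromide | CC1=CCCC(C)(C)[C@H]1/C=C/C(C)=C/C[P+](c1ccccc1)(c1ccccc1)c1ccccc1.[Br-] | intermediate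
18 | (2E,4E,6E)-2,7-dimethylocta-2,4,6-trienedial | O=C/C(C)=C/C=C/C=C(C)/C=O | starting material
19 | ylide of 17, [(2E,4E)-3-methyl-5-[(1R)-2,6,6-trimethylcyclohex-2-en-1-yl]penta-2,4-dien-1-ylidene]triphenylphosphorane | CC1=CCCC(C)(C)[C@H]1/C=C/C(C)=C/C=P(c1ccccc1)(c1ccccc1)c1ccccc1 | intermediate (not isolated)
20 | (6R)-12'-apo-ε-caroten-12'-al (C25 aldehyde, drawn all-E; formed with its 11Z isomer) | CC1=CCCC(C)(C)[C@H]1/C=C/C(C)=C/C=C/C(C)=C/C=C/C=C(C)/C=O | intermediate (not isolated)
21 | (6R,6'R)-ε,ε-carotene | CC1=CCCC(C)(C)[C@H]1/C=C/C(C)=C/C=C/C(C)=C/C=C/C=C(C)/C=C/C=C(C)/C=C/[C@H]1C(C)=CCCC1(C)C | target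

Total step count: 11. Longest linear sequence: 11 steps (1 to 21).

**Steps most likely to fail**

Step 5. The ester tether prefers the s-trans ester conformation, so the cycloaddition may be slow enough for radical polymerisation of the methacrylate or thermal 1,3-acyloxy shift of the allylic and propargylic ester to overtake it. Facial control may also be incomplete, because the slim propynyl group exerts only moderate A(1,3) strain; the C6 epimer is a diastereomer of 8 and of 12 and could be removed at either stage. The fallback replaces the covalent ester by a magnesium template and sets out from 5. Alcohol 5 is deprotonated with MeMgBr in toluene and treated with methyl methacrylate at rt to 60 °C. The magnesium alkoxide binds and activates the ester carbonyl, so the cycloaddition runs inside the complex with the same tether-enforced regiochemistry and the same A(1,3)-controlled face. It should give the cis hydroxy ester methyl (1R,2S)-2-[(1S)-1-hydroxybut-2-yn-1-yl]-1,3-dimethylcyclohex-3-ene-1-carboxylate F1. Reduction with i-Bu2AlH at −78 °C gives the cis-fused lactol F2, the C1 epimer of 9. Under the conditions of step 7 this passes through the cis hydroxy tosylhydrazone F3 and comes back to the route at 12, where C1 is no longer stereogenic.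

Step 7. Ring–chain tautomerism may hold the material as the lactol or as a cyclic N,O-aminal, so that little open hydrazone is present. Condensation at the neopentyl carbon may be slow, and excess borane may begin to hydroborate the alkyne. The fallback avoids a carbonyl at this carbon altogether by a temporary silicon connection and sets out from 5. Alcohol 5 is silylated with chloro(dimethyl)(2-methylprop-2-en-1-yl)silane (from 2-methylallylmagnesium chloride and Me2SiCl2; imidazole, CH2Cl2) to the silyl ether dimethyl{[(4S,5E)-6-methylocta-5,7-dien-2-yn-4-yl]oxy}(2-methylprop-2-en-1-yl)silane F4. Thermal intramolecular Diels–Alder reaction (toluene, sealed tube, 200 °C) under the same A(1,3) control gives the fused oxasilinane 3,3,4a,8-tetramethyl-1-(prop-1-yn-1-yl)-3,4,4a,5,6,8a-hexahydro-1H-2,3-benzoxasiline F5. Protodesilylation (Bu4NF, DMF, 80 °C) cleaves the Si–O and Si–CH2 bonds, turns the silylmethyl group into the second methyl on C1, and comes back to the route at 12.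

Step 8. At the temperature a hindered secondary propargylic alcohol needs, Rupe-type dehydration to enynes, migration of the ring double bond into conjugation or epimerisation at C6 may compete with the oxygen transposition. The fallback treats the alkyne as a masked ketone and sets out from 12. Trans-hydrosilylation with benzyldimethylsilane and [Cp*Ru(MeCN)3]PF6 (acetone, rt) places silicon on C9 and gives the vinylsilane (1S,2Z)-3-[benzyl(dimethyl)silyl]-1-[(1R)-2,6,6-trimethylcyclohex-2-en-1-yl]but-2-en-1-ol F6. Tamao–Fleming oxidation (Bu4NF, then H2O2, KHCO3, MeOH/THF) gives the β-hydroxy ketone (4R)-4-hydroxy-4-[(1R)-2,6,6-trimethylcyclohex-2-en-1-yl]butan-2-one F7. Treatment with MsCl and Et3N (CH2Cl2, 0 °C to rt) forms the mesylate (1R)-3-oxo-1-[(1R)-2,6,6-trimethylcyclohex-2-en-1-yl]butyl methanesulfonate F8, which eliminates in the flask (E1cB) to the (E)-enone and comes back to the route at 13.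

**Further compounds**

F1 | step 5 | methyl (1R,2S)-2-[(1S)-1-hydroxybut-2-yn-1-yl]-1,3-dimethylcyclohex-3-ene-1-carboxylate | CC#C[C@@H](O)[C@H]1C(C)=CCC[C@@]1(C)C(=O)OC
F2 | step 5 | (3S,3aS,7aR)-4,7a-dimethyl-3-(prop-1-yn-1-yl)-1,3,3a,6,7,7a-hexahydro-2-benzofuran-1-ol (cis-fused, anomer mixture) | CC#C[C@H]1OC(O)[C@]2(C)CCC=C(C)[C@H]12
F3 | step 5 | N'-[(E)-{(1R,2S)-2-[(1S)-1-hydroxybut-2-yn-1-yl]-1,3-dimethylcyclohex-3-en-1-yl}methylidene]-4-methylbenzenesulfonohydrazide | CC#C[C@@H](O)[C@H]1C(C)=CCC[C@@]1(C)/C=N/NS(=O)(=O)c1ccc(C)cc1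
F4 | step 7 | dimethyl{[(4S,5E)-6-methylocta-5,7-dien-2-yn-4-yl]oxy}(2-methylprop-2-en-1-yl)silane | CC#C[C@@H](O[Si](C)(C)CC(C)=C)/C=C(C)/C=C
F5 | step 7 | 3,3,4a,8-tetramethyl-1-(prop-1-yn-1-yl)-3,4,4a,5,6,8a-hexahydro-1H-2,3-benzoxasiline (C1 and C8a configured as C3 and C3a of 8, trans-fused isomer drawn) | CC#C[C@H]1O[Si](C)(C)C[C@@]2(C)CCC=C(C)[C@H]12
F6 | step 8 | (1S,2Z)-3-[benzyl(dimethyl)silyl]-1-[(1R)-2,6,6-trimethylcyclohex-2-en-1-yl]but-2-en-1-ol | C/C([Si](C)(C)Cc1ccccc1)=C/[C@@H](O)[C@H]1C(C)=CCCC1(C)C
F7 | step 8 | (4R)-4-hydroxy-4-[(1R)-2,6,6-trimethylcyclohex-2-en-1-yl]butan-2-one | CC(=O)C[C@@H](O)[C@H]1C(C)=CCCC1(C)C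
F8 | step 8 | (1R)-3-oxo-1-[(1R)-2,6,6-trimethylcyclohex-2-en-1-yl]butyl methanesulfonate | CC(=O)C[C@@H](OS(C)(=O)=O)[C@H]1C(C)=CCCC1(C)C
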